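The flasks south-west and west were to be read at 30 min, so I first asked whether that was long enough.

| flask | J | Q | temperature | remark | time |
|---|---|---|---|---|---|
| green | 0.067 M | 1.1 equiv | −25 °C | run made earlier |  |
| red | 0.15 M | 1.1 equiv | −8 °C | run made earlier |  |
| grey | 0.10 M | 1.7 equiv | −25 °C | run made earlier |  |
| south-west | 0.10 M | 1.10 equiv | −20 °C |  | 30 min |
| west | 0.10 M | 1.10 equiv | 5 °C |  | 30 min |

| run | time / min | X / % |
|---|---|---|
| green | 1.33 | 12.4 |
| green | 2.50 | 18.1 |
| green | 4.00 | 25.9 |
| green | 6.00 | 30.5 |
| green | 10.0 | 37.4 |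
| green | 20.0 | 45.0 |
| red | 1.50 | 46.2 |
| red | 3.00 | 56.9 |
| red | 6.00 | 65.9 |
| red | 8.00 | 68.7 |
| red | 12.0 | 70.8 |
| grey | 4.00 | 44.8 |
| grey | 8.00 | 56.0 |
| grey | 10.0 | 54.7 |
| grey | 15.0 | 58.1 |
| grey | 20.0 | 55.6 |

(readings scatter by 1 percentage point)

- which flask leads in amount of X, in percent of the J charged ("all alike" within 1.5 percentage points) (south-west / west / all alike)
- how much X is there at the end, in percent of the J charged: south-west
- how much X is there at the end, in percent of the J charged: west

- a species is counted by the J in it: one Z counts as two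
- the numbers in the tables scatter with a standard deviation of 1 percentage point
- reactions considered so far: J + Q -> X; Q + X <-> E; 2 J -> Z; X <-> G

Grey stood level from 8.00 min on at −25 °C. Starting Q multiplied by time in south-west came to 2.43 times that product in grey, and south-west was warmer. But that product counts Q as it stood at the start, and south-west was charged with less Q per J than grey, so I could only assume that south-west stood near a level by the reading.

The level was then what mattered. Grey's readings from 8.00 min on average 56.1%, red's last reading is 70.8%, and a straight line in temperature between them passes 0.604 at −20 °C. I called this the keep, the X standing per equivalent of Q spent, and froze it against the charge of Q. My weak link was the assumption that south-west spent 1 equivalent of Q, which made its X 60.4%.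

The forecast gave 61% for south-west and 75% for west, so west in the lead: “West finishes fully and should have less E”.

The flasks gave 60.7% in south-west and 59.7% in west, so the answer was all alike.

    J + Q → X (k = 0.0330 M⁻¹ s⁻¹, Ea = 36.0 kJ mol⁻¹)
    Q + X ⇌ E (K = 400 M⁻¹, k = 9.90 × 10⁻⁴ M⁻¹ s⁻¹, Ea = 52.0 kJ mol⁻¹, ΔH = −8.00 kJ mol⁻¹)
    2 J → Z (k = 0.00300 M⁻¹ s⁻¹, Ea = 53.0 kJ mol⁻¹)
    X ⇌ G (K = 0.310, k = 0.00260 s⁻¹, Ea = 76.0 kJ mol⁻¹, ΔH = −61.0 kJ mol⁻¹)
    (constants at −20 °C)

At the reading south-west was not finished: it still held 6.5% of its J and kept 22% of its Q, so it had spent 0.860 equivalents, not 1. Reforged on that amount, its keep became 0.706 in place of 0.604. A neighbour of south-west, charged with 0.660 equiv of Q, had Q as its limiting reagent, with 9.3% of that Q left and 21% of its J. It had spent 0.598 equivalents, so the reforged keep gives 42.2% of X, and that flask held 44.3%.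

The readings were generated by integration with constants of no real substance; the scatter is artificial.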